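**Remark:** target 24 has no stereocentre and is drawn as the diketo tautomer, although the chelated enol should predominate; compounds 2, 8 (as a THF solution), 11, 12 and 16 are taken as articles of commerce.
Abbreviations: TBS = tert-butyldimethylsilyl; prenyl = 3-methylbut-2-en-1-yl.

## Analysis of the target

Compound 24 is an unsymmetrical dibenzoylmethane. A three-carbon chain (C=O, CH2, C=O) joins ring A, a 4-hydroxy-2-methoxy-3-prenylphenyl group, to ring B, a 4-hydroxy-3-prenylphenyl group; there is no other ring. It has no stereocentre, and both prenyl alkenes end in geminal methyl groups, so no stereochemical relationship has to be controlled. The sensitive groups are the two ortho-prenyl phenols, which cyclise onto their own alkenes under acid and do not survive hydrogenation, and the 1,3-diketone, which is acidic, chelating and open to retro-Claisen cleavage by hard base. The real difficulty is ring A: four contiguous substituents, the prenyl group wedged between two oxygens, and the oxygen next to the carbonyl (C2) methylated while the remote one (C4) is free. A resorcinol ketone offers the reverse, because its C2 hydroxyl is hydrogen-bonded to the carbonyl and is alkylated last, and C-prenylation does not reliably choose C3 over C5. The strategy rests on the ring A pattern itself: acyl at C1, OMe at C2, prenyl at C3, oxygen at C4 and hydrogen at C5 and C6. A four-carbon diene (C2 to C5) with a ketene dimethyl acetal terminus, a prenyl group, a silyloxy group and a CH2 terminus delivers exactly this on cycloaddition to a terminal acetylenic ketone (C1 and C6) and loss of methanol. The second carbonyl of the chain can stay latent as an alkyne, so the dienophile can be a cross-conjugated diynone that already carries ring B.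

## Retrosynthetic reasoning

**From 24 to 23.** The two phenolic O–H bonds are exchanged for O–Si bonds. Silyl ethers are preferred to acetal or alkyl protection because they leave under near-neutral desilylation, whereas acid strong enough to cleave an acetal would also close the ortho-prenyl phenols to cyclic ethers. The forward step only has to break two O–Si bonds without disturbing the diketone.

**From 23 to 21.** The oxygen of the carbonyl next to ring B is removed and the CH2–C(=O) unit is written as an alkyne, so 23 is the hydrate of ynone 21. The cut is made here, and not at a C–C bond of the chain, because the ynone has no acidic methylene, cannot chelate and is the direct product of a cycloaddition to a diynone. In the forward direction a secondary amine adds to the alkyne carbon remote from the carbonyl to give enaminone 22, and dilute acid hydrolyses it. Only one orientation of addition is possible, so the hydration is regiospecific.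

**From 21 to 19 and 10.** Ring A is opened at C1–C2 and C5–C6, the two bonds of a Diels–Alder reaction, after one methoxy group has been added back to C2 to give the cyclohexadiene ketal 20. This is the only cut that creates the acyl, OMe, prenyl and oxygen substituents in their final positions in one operation and delivers the two oxygens already differentiated (one as a methyl ether, one as a silyl ether). It removes both the regioselective prenylation and the methylation of a chelated phenol from the plan. The forward reaction must join the CH2 terminus of diene 19 to the unsubstituted alkyne carbon of 10, leave the internal aryl alkyne of 10 untouched, and aromatise by expelling one methoxy group.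

**From 19 to 17.** The O–Si bond of the silyl dienol ether is cut. Diene 19 is the enol silyl ether of acylketene acetal 17, reached through enolate 18. The acetyl methyl group is the only position of 17 with an α-hydrogen, so enolisation has no regiochemical choice.

**From 17 to 15 and 16.** The bond between the acetyl carbonyl and the ketene acetal carbon that carries the prenyl group is cut. Ketene acetal 15 is nucleophilic at exactly that carbon, so acylation by 16 forms the bond directly and the ketene acetal double bond is regenerated by loss of a proton.

**From 15 to 14, and from 14 to 11 and 12.** An ester enolate is alkylated on carbon rather than on oxygen, so the ketene acetal is not taken from an ester. It is taken from the orthoester oxidation level: in 14 one methoxy group can be ionised and the cation deprotonated. Orthoester 14 is cut at the bond between its central carbon and the chain, which leads to Grignard reagent 13 (from bromide 11) and orthocarbonate 12. The prenyl unit thus arrives as a preformed sp3 chain and no allylic transposition can occur.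

**From 10 to 7 and 8.** The ketone of 10 is taken back to carbinol 9, and 9 is cut between the carbinol carbon and the terminal ethynyl group. Addition of 8 to ynal 7 forms this bond, and a mild neutral oxidation then gives the diynone without exposing it to base.

**From 7 to 1 and 2.** The formyl carbon of 7 is removed to give acetylide 6, which comes from dibromoalkene 5 and so from aldehyde 4 by one-carbon homologation. Aldehyde 4 is the silyl ether of 3, and 3 is cut at the aryl–CH2 bond to 1 and 2. The para position of 1 is blocked, so C-alkylation can occur only ortho to the oxygen.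

## Alternatives that were turned down

**Alternative 1:** The diketone is masked as isoxazole A1 and disconnected to aldoxime A2 and ring B alkyne A4. Forward, oxidation of A2 gives nitrile oxide A3, which adds to A4 in a 1,3-dipolar cycloaddition.
- For it: this cycloaddition is more secure than the chosen key step. A terminal alkyne gives the 3,5-disubstituted isoxazole almost by rule, both partners are stable and storable (unlike 10 and 19), and A1 tolerates a wide range of later conditions.
- Against it: A2 already contains the full acyl/OMe/prenyl/oxygen array of ring A, so the central problem of the target is not solved but moved into an unspecified arene synthesis. Unmasking A1 needs a reductive N–O cleavage in the presence of two trisubstituted alkenes, then hydrolysis. The methoxymethyl ethers then need acid, which is what the ortho-prenyl phenols tolerate least. The oxidant that generates A3 also meets two electron-rich alkenes.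
- Comparison: the chosen route has a less certain key step, but it builds ring A with its substituents in place and ends with non-reductive, near-neutral operations.

**Alternative 2:** Both aryl–CH2 bonds are cut at the end: diiodide A6 is coupled twice with prenylzinc bromide A7 under zerovalent palladium with a bulky biaryl dialkylphosphine to give A5, the bis(methoxymethyl) ether of the target.
- For it: it is stronger on step economy. The diketone skeleton comes from simple iodoarenes and both prenyl groups arrive in one operation.
- Against it: A6 has an acidic methylene between two carbonyls, which will be deprotonated by A7 and can bind the metal. The ring A iodide sits between two ortho oxygen substituents, where the outcome of reductive elimination from the allylpalladium intermediate is least predictable. α-Coupling must win over γ-coupling at two different sites, and any reverse-prenyl connectivity at either ring gives isomers of identical mass and polarity. Preparing A6 still requires the methylated C2 oxygen and the protected C4 oxygen of ring A, and the end again needs acid.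
- Comparison: the chosen route is longer, but it carries the ring A prenyl group in as a preformed sp3 chain from 11, so linear connectivity at the hindered site is not in question.

**Alternative 3:** The ynone is assembled by a three-component carbonylative Sonogashira coupling: ring B iodide A9, carbon monoxide A11 and ring A alkyne A10 give ynone A8, whose carbonyl lies on ring B.
- For it: A8 and 21 are regioisomeric ynones that converge on the same diketone after hydration, so the endgame is shared. The coupling joins two stable aryl partners in one step, and A9 needs far fewer steps than diynone 10. On convergence and on the ring B side this alternative is stronger.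
- Against it: A10 needs the same four contiguous substituents on ring A as the target, with an ethynyl group in place of the acyl group, and the coupling does nothing to build them. The coupling also has to beat direct, non-carbonylative alkynylation and alkyne homocoupling. The methoxymethyl ethers bring back the acidic deprotection.
- Comparison: the chosen route spends more steps on ring B, and in return ring A comes from acyclic material with its regiochemistry set by the polarisation of the diene.

Key step: step 11

## Route

**Step 1**
Reactants: 1 4-hydroxybenzaldehyde; 2 prenyl bromide (1-bromo-3-methylbut-2-ene)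
Product: 3 4-hydroxy-3-prenylbenzaldehyde
Conditions: 10% aq. KOH, rt
Reagents that add atoms: none
Why: Phenoxide C-alkylation: in water the phenoxide oxygen is tightly solvated, so the ambident anion reacts in part through its ortho carbon with the primary allylic bromide (SN2, linear prenyl), the para position being blocked by the formyl group; the O-prenyl ether is the expected by-product and is separated.

**Step 2**
Reactants: 3 4-hydroxy-3-prenylbenzaldehyde
Product: 4 4-(TBS-oxy)-3-prenylbenzaldehyde
Conditions: TBSCl, imidazole, DMF, rt
Reagents that add atoms: tert-butyldimethylsilyl chloride (TBSCl), CC(C)(C)[Si](C)(C)Cl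
Why: Standard imidazole-promoted silylation of a phenol; the aryl silyl ether masks the acidic OH for the organolithium and Grignard steps and is later removed by fluoride without acid.

**Step 3**
Reactants: 4 4-(TBS-oxy)-3-prenylbenzaldehyde
Product: 5 tert-butyl[4-(2,2-dibromoethenyl)-2-prenylphenoxy]dimethylsilane
Conditions: CBr4, PPh3, Zn, CH2Cl2, rt
Reagents that add atoms: carbon tetrabromide, BrC(Br)(Br)Br
Why: First stage of the Corey–Fuchs homologation: the ylide Ph3P=CBr2 formed from CBr4, PPh3 and Zn undergoes a Wittig reaction with the aldehyde, and because Zn takes up the bromine no Ph3PBr2 or HBr is left to attack the prenyl alkene.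

**Step 4**
Reactants: 5 tert-butyl[4-(2,2-dibromoethenyl)-2-prenylphenoxy]dimethylsilane
Product: 7 3-[4-(TBS-oxy)-3-prenylphenyl]prop-2-ynal, via lithium arylacetylide 6 (not isolated)
Conditions: n-BuLi (2.1 equiv), THF, −78 °C; DMF, −78 → 0 °C; aq. KH2PO4
Reagents that add atoms: N,N-dimethylformamide, CN(C)C=O
Why: Second stage of the Corey–Fuchs sequence: bromine–lithium exchange and Fritsch–Buttenberg–Wiechell rearrangement give the alkyne, the second equivalent of n-BuLi deprotonates it to 6, and 6 is formylated by DMF; a buffered reverse quench releases the ynal without amine conjugate addition.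

**Step 5**
Reactants: 7 3-[4-(TBS-oxy)-3-prenylphenyl]prop-2-ynal; 8 ethynylmagnesium bromide
Product: 9 rac-1-[4-(TBS-oxy)-3-prenylphenyl]penta-1,4-diyn-3-ol
Conditions: THF, −78 → 0 °C; aq. NH4Cl
Reagents that add atoms: none
Why: 1,2-Addition of an alkynyl Grignard reagent to the ynal (hard nucleophile, no conjugate addition); the carbinol centre is formed racemic without control, which is immaterial because step 6 removes it.

**Step 6**
Reactants: 9 rac-1-[4-(TBS-oxy)-3-prenylphenyl]penta-1,4-diyn-3-ol
Product: 10 1-[4-(TBS-oxy)-3-prenylphenyl]penta-1,4-diyn-3-one
Conditions: MnO2, CH2Cl2, 0 °C → rt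
Reagents that add atoms: none
Why: Activated MnO2 oxidises the doubly propargylic alcohol under neutral heterogeneous conditions, so the base- and nucleophile-sensitive terminal diynone is obtained by filtration and used at once in step 11.

**Step 7**
Reactants: 11 5-bromo-2-methylpent-2-ene; 12 tetramethyl orthocarbonate
Product: 14 1,1,1-trimethoxy-5-methylhex-4-ene, via homoprenylmagnesium bromide 13 (not isolated)
Conditions: Mg, THF, reflux; C(OMe)4, Et2O–THF, reflux; aq. NaHCO3
Reagents that add atoms: none
Why: Grignard formation followed by the Tschitschibabin orthoester synthesis: magnesium-assisted loss of one methoxide from the orthocarbonate and C–C bond formation give the orthoester, which is less electrophilic than 12 so a second addition is slow; the basic work-up preserves the orthoester.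

**Step 8**
Reactants: 14 1,1,1-trimethoxy-5-methylhex-4-ene
Product: 15 1,1-dimethoxy-5-methylhexa-1,4-diene
Conditions: TMSOTf, i-Pr2NEt, CH2Cl2, −20 °C → rt
Reagents that add atoms: none
Why: Elimination of methanol from an orthoester to a ketene acetal: TMSOTf abstracts one methoxy group to give the dimethoxycarbenium ion and the hindered amine removes the adjacent proton (the same manifold as the acetal-to-enol-ether conversion); the medium stays basic, so the trisubstituted alkene and the product are not protonated.

**Step 9**
Reactants: 15 1,1-dimethoxy-5-methylhexa-1,4-diene; 16 acetyl chloride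
Product: 17 3-(dimethoxymethylidene)-6-methylhept-5-en-2-one
Conditions: pyridine, CH2Cl2, −20 → 0 °C
Reagents that add atoms: none
Why: C-Acylation of a ketene acetal by an acid chloride: the nucleophilic β-carbon of 15 attacks the acylpyridinium ion, and pyridine removes the now doubly activated proton from the dimethoxycarbenium intermediate faster than chloride can demethylate it, giving the push–pull acylketene acetal.

**Step 10**
Reactants: 17 3-(dimethoxymethylidene)-6-methylhept-5-en-2-one
Product: 19 tert-butyl{[3-(dimethoxymethylidene)-6-methylhepta-1,5-dien-2-yl]oxy}dimethylsilane (1,1-dimethoxy-2-prenyl-3-(TBS-oxy)buta-1,3-diene), via lithium dienolate 18 (not isolated)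
Conditions: LDA (LiN(i-Pr)2), THF, −78 °C; TBSCl, DMPU, −78 → 0 °C
Reagents that add atoms: tert-butyldimethylsilyl chloride (TBSCl), CC(C)(C)[Si](C)(C)Cl
Why: Kinetic deprotonation of the acetyl methyl group, the only α-position with a hydrogen, gives cross-conjugated enolate 18, which is silylated on oxygen to the silyl dienol ether; TBS is chosen so that this oxygen survives the aromatisation as an aryl silyl ether.

**Step 11**
Reactants: 19 1,1-dimethoxy-2-prenyl-3-(TBS-oxy)buta-1,3-diene; 10 1-[4-(TBS-oxy)-3-prenylphenyl]penta-1,4-diyn-3-one
Product: 21 1-[4-(TBS-oxy)-2-methoxy-3-prenylphenyl]-3-[4-(TBS-oxy)-3-prenylphenyl]prop-2-yn-1-one, via cyclohexadiene ketal adduct 20 (not isolated)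
Conditions: toluene, 0 → 40 °C; PPTS (cat.), rt
Reagents that add atoms: none
Why: This is a Diels–Alder benzannulation of a 1,1-dialkoxy-3-silyloxybutadiene with an acetylenic ketone, the known route to resorcinol monomethyl ethers. The ketene acetal and the silyl enol ether both push electron density to the CH2 terminus of 19, which bonds to the unsubstituted alkyne carbon of 10 in a concerted but strongly asynchronous (4+2) process; at the stepwise limit this is a Michael addition followed by attack of the allenolate carbon on the dimethoxycarbenium carbon, a six-membered closure in which the attacked C=O+ bond lies outside the ring. C5–C6 therefore forms ahead of C1–C2, and the product is the cyclohexa-1,4-diene ketal 20, which has no stereocentre. 1,4-Elimination of methanol from 20 (hydrogen from the ring CH2, methoxy from the ketal carbon), completed by a trace of PPTS, aromatises it irreversibly to 21. The step needs regioselectivity, and the polarisation of the diene secures it: the ketene acetal carbon can only end up ortho to the acyl group, which puts OMe at C2, prenyl at C3 and the silyloxy group at C4. It also needs site selectivity between the two alkynes of 10: the terminal alkyne is unhindered and the more electrophilic, whereas the internal one carries a bulky, electron-donating aryl group, and the ynone of 21 is deactivated in the same way, so a second cycloaddition should be slow. The silyl enol ether oxygen is carried into the arene as an aryl TBS ether, so the two ring A oxygens emerge differentiated. No stereocentre is formed.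

**Step 12**
Reactants: 21 1-[4-(TBS-oxy)-2-methoxy-3-prenylphenyl]-3-[4-(TBS-oxy)-3-prenylphenyl]prop-2-yn-1-one
Product: 23 1-[4-(TBS-oxy)-2-methoxy-3-prenylphenyl]-3-[4-(TBS-oxy)-3-prenylphenyl]propane-1,3-dione, via pyrrolidine enaminone 22 (not isolated)
Conditions: pyrrolidine, CH2Cl2, rt; 1 M aq. HCl, THF, 0 °C → rt
Reagents that add atoms: water, O
Why: Aza-Michael addition of the secondary amine to the ynone gives vinylogous amide 22 (amine on the carbon bearing ring B, E geometry expected and of no consequence), and C-protonation and hydrolysis of the iminium ion in dilute acid release the 1,3-diketone, so the net result is a regiospecific hydration; aryl TBS ethers and the prenyl alkenes should tolerate the brief dilute-acid treatment.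

**Step 13**
Reactants: 23 1-[4-(TBS-oxy)-2-methoxy-3-prenylphenyl]-3-[4-(TBS-oxy)-3-prenylphenyl]propane-1,3-dione
Product: 24 1-[4-hydroxy-2-methoxy-3-prenylphenyl]-3-[4-hydroxy-3-prenylphenyl]propane-1,3-dione (target)
Conditions: TBAF, AcOH, THF, 0 °C → rt
Reagents that add atoms: none
Why: Fluoride cleaves both aryl silyl ethers; buffering with AcOH keeps the medium near neutral, so the diketone is not exposed to basic phenoxide or enolate chemistry and no acid strong enough to cyclise the ortho-prenyl phenols is present.

## Compound list

1 | 4-hydroxybenzaldehyde | O=Cc1ccc(O)cc1 | starting material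
2 | prenyl bromide (1-bromo-3-methylbut-2-ene) | CC(C)=CCBr | starting material
3 | 4-hydroxy-3-(3-methylbut-2-en-1-yl)benzaldehyde | O=Cc1ccc(O)c(CC=C(C)C)c1 | intermediate
4 | 4-[(tert-butyldimethylsilyl)oxy]-3-(3-methylbut-2-en-1-yl)benzaldehyde | O=Cc1ccc(O[Si](C)(C)C(C)(C)C)c(CC=C(C)C)c1 | intermediate
5 | tert-butyl[4-(2,2-dibromoethenyl)-2-(3-methylbut-2-en-1-yl)phenoxy]dimethylsilane | BrC(Br)=Cc1ccc(O[Si](C)(C)C(C)(C)C)c(CC=C(C)C)c1 | intermediate
6 | lithium {4-[(tert-butyldimethylsilyl)oxy]-3-(3-methylbut-2-en-1-yl)phenyl}acetylide | [Li]C#Cc1ccc(O[Si](C)(C)C(C)(C)C)c(CC=C(C)C)c1 | intermediate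
7 | 3-{4-[(tert-butyldimethylsilyl)oxy]-3-(3-methylbut-2-en-1-yl)phenyl}prop-2-ynal | O=CC#Cc1ccc(O[Si](C)(C)C(C)(C)C)c(CC=C(C)C)c1 | intermediate
8 | ethynylmagnesium bromide | C#C[Mg]Br | starting material
9 | rac-1-{4-[(tert-butyldimethylsilyl)oxy]-3-(3-methylbut-2-en-1-yl)phenyl}penta-1,4-diyn-3-ol (racemic) | C#CC(O)C#Cc1ccc(O[Si](C)(C)C(C)(C)C)c(CC=C(C)C)c1 | intermediate
10 | 1-{4-[(tert-butyldimethylsilyl)oxy]-3-(3-methylbut-2-en-1-yl)phenyl}penta-1,4-diyn-3-one | C#CC(=O)C#Cc1ccc(O[Si](C)(C)C(C)(C)C)c(CC=C(C)C)c1 | intermediate
11 | 5-bromo-2-methylpent-2-ene | CC(C)=CCCBr | starting material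
12 | tetramethyl orthocarbonate (tetramethoxymethane) | COC(OC)(OC)OC | starting material
13 | (4-methylpent-3-en-1-yl)magnesium bromide | CC(C)=CCC[Mg]Br | intermediate
14 | 1,1,1-trimethoxy-5-methylhex-4-ene | COC(OC)(OC)CCC=C(C)C | intermediate
15 | 1,1-dimethoxy-5-methylhexa-1,4-diene | COC(OC)=CCC=C(C)C | intermediate
16 | acetyl chloride | CC(=O)Cl | starting material
17 | 3-(dimethoxymethylidene)-6-methylhept-5-en-2-one | CC(=O)C(CC=C(C)C)=C(OC)OC | intermediate
18 | lithium 3-(dimethoxymethylidene)-6-methylhepta-1,5-dien-2-olate | [Li]OC(=C)C(CC=C(C)C)=C(OC)OC | intermediate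
19 | tert-butyl{[3-(dimethoxymethylidene)-6-methylhepta-1,5-dien-2-yl]oxy}dimethylsilane | COC(OC)=C(CC=C(C)C)C(=C)O[Si](C)(C)C(C)(C)C | intermediate
20 | 1-{4-[(tert-butyldimethylsilyl)oxy]-6,6-dimethoxy-5-(3-methylbut-2-en-1-yl)cyclohexa-1,4-dien-1-yl}-3-{4-[(tert-butyldimethylsilyl)oxy]-3-(3-methylbut-2-en-1-yl)phenyl}prop-2-yn-1-one | COC1(OC)C(C(=O)C#Cc2ccc(O[Si](C)(C)C(C)(C)C)c(CC=C(C)C)c2)=CCC(O[Si](C)(C)C(C)(C)C)=C1CC=C(C)C | intermediate
21 | 1-{4-[(tert-butyldimethylsilyl)oxy]-2-methoxy-3-(3-methylbut-2-en-1-yl)phenyl}-3-{4-[(tert-butyldimethylsilyl)oxy]-3-(3-methylbut-2-en-1-yl)phenyl}prop-2-yn-1-one | COc1c(C(=O)C#Cc2ccc(O[Si](C)(C)C(C)(C)C)c(CC=C(C)C)c2)ccc(O[Si](C)(C)C(C)(C)C)c1CC=C(C)C | intermediate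
22 | (2E)-1-{4-[(tert-butyldimethylsilyl)oxy]-2-methoxy-3-(3-methylbut-2-en-1-yl)phenyl}-3-{4-[(tert-butyldimethylsilyl)oxy]-3-(3-methylbut-2-en-1-yl)phenyl}-3-(pyrrolidin-1-yl)prop-2-en-1-one | COc1c(C(=O)/C=C(/N2CCCC2)c2ccc(O[Si](C)(C)C(C)(C)C)c(CC=C(C)C)c2)ccc(O[Si](C)(C)C(C)(C)C)c1CC=C(C)C | intermediate
23 | 1-{4-[(tert-butyldimethylsilyl)oxy]-2-methoxy-3-(3-methylbut-2-en-1-yl)phenyl}-3-{4-[(tert-butyldimethylsilyl)oxy]-3-(3-methylbut-2-en-1-yl)phenyl}propane-1,3-dione | COc1c(C(=O)CC(=O)c2ccc(O[Si](C)(C)C(C)(C)C)c(CC=C(C)C)c2)ccc(O[Si](C)(C)C(C)(C)C)c1CC=C(C)C | intermediate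
24 | 1-[4-hydroxy-2-methoxy-3-(3-methylbut-2-en-1-yl)phenyl]-3-[4-hydroxy-3-(3-methylbut-2-en-1-yl)phenyl]propane-1,3-dione | COc1c(C(=O)CC(=O)c2ccc(O)c(CC=C(C)C)c2)ccc(O)c1CC=C(C)C | target

## Step count and risk

Total step count: 13. Longest linear sequence: 9 steps (steps 1 to 6, then 11, 12 and 13); the diene arm (steps 7 to 10) joins at step 11.

**Step 11 (key step).** The prenyl group at C2 of the diene sits between the two oxygenated carbons and may keep 19 from reaching the cisoid geometry needed for ring closure. Simple Michael addition with silyl transfer, or oligomerisation of the very electrophilic terminal diynone, would then outrun the cycloaddition. Adventitious acid can also hydrolyse the ketene acetal before it reacts.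
- Fallback: it sets out from 19 and 4 and comes back at 23.
- Diene 19 is heated with methyl propiolate, the simplest acetylenic ester. The same cycloaddition and loss of methanol should give methyl 4-[(tert-butyldimethylsilyl)oxy]-2-methoxy-3-(3-methylbut-2-en-1-yl)benzoate F1.
- Aldehyde 4 is treated with MeMgBr to give rac-1-{4-[(tert-butyldimethylsilyl)oxy]-3-(3-methylbut-2-en-1-yl)phenyl}ethan-1-ol F2, which MnO2 oxidises to 1-{4-[(tert-butyldimethylsilyl)oxy]-3-(3-methylbut-2-en-1-yl)phenyl}ethan-1-one F3.
- Crossed Claisen condensation of the lithium enolate of F3 (LiN(SiMe3)2, THF) with F1 then gives 23 directly, so the diynone and the hydration are no longer needed.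

**Step 9.** Chloride may demethylate the dimethoxycarbenium intermediate before it is deprotonated, which would return a β-keto ester instead of the acylketene acetal. Acetyl chloride may also be diverted to ketene by the base.
- Fallback: it sets out from 16 and comes back at 17, and it also bypasses steps 7 and 8.
- Acetyl chloride 16 acylates commercial 1,1-dimethoxyethene, which has no substituent to slow the attack, giving 4,4-dimethoxybut-3-en-2-one F4.
- Iodination at the nucleophilic α-carbon of this push–pull alkene (I2, pyridine) gives 3-iodo-4,4-dimethoxybut-3-en-2-one F5.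
- Stille coupling with tributyl(3-methylbut-2-en-1-yl)stannane (Pd(PPh3)4, CuI, DMF) installs the prenyl group and gives 17.

**Step 8.** The dimethoxycarbenium ion may transfer a methyl group instead of losing a proton, which reverts the material to the ester oxidation level. The ketene acetal formed may also condense with unreacted cation, and hydrolysis during isolation is a further loss.
- Fallback: it sets out from 11 and comes back at 15.
- Bromide 11 is oxidised with trimethylamine N-oxide in DMSO (Kornblum-type oxidation) to 4-methylpent-3-enal F6.
- Lithiated (dimethoxymethyl)diphenylphosphine oxide is added at low temperature to give rac-1-(diphenylphosphoryl)-1,1-dimethoxy-5-methylhex-4-en-2-ol F7.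
- Horner–Wittig elimination with KOtBu then forms the ketene acetal double bond of 15.

**Step 1.** O-Alkylation competes with C-alkylation of the ambident phenoxide, and double alkylation and incomplete conversion lower the throughput of the first step.
- Fallback: it sets out from 1 and comes back at 4.
- Compound 1 is O-allylated (allyl bromide, K2CO3) to 4-(prop-2-en-1-yloxy)benzaldehyde F8.
- Aromatic Claisen rearrangement near 200 °C gives 4-hydroxy-3-(prop-2-en-1-yl)benzaldehyde F9, and silylation gives 4-[(tert-butyldimethylsilyl)oxy]-3-(prop-2-en-1-yl)benzaldehyde F10.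
- Cross-metathesis with 2-methylbut-2-ene (second-generation Grubbs catalyst) converts the allyl group into the prenyl group of 4.

**Step 12.** Hydrolysis of the diaryl vinylogous amide may stall in acid mild enough to spare the silyl ethers, and forcing it risks partial desilylation and acid-promoted cyclisation of a liberated prenyl phenol.
- Fallback: it sets out from 21 and comes back at 23 and makes no new compound (F0).
- The ynone is hydrated directly by π-acid catalysis (Ph3PAuCl and AgOTf, wet 1,4-dioxane). Water attacks the alkyne carbon remote from the carbonyl, and no amine or mineral acid is used.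

## Further compounds

F1 | step 11 | methyl 4-[(tert-butyldimethylsilyl)oxy]-2-methoxy-3-(3-methylbut-2-en-1-yl)benzoate | COC(=O)c1ccc(O[Si](C)(C)C(C)(C)C)c(CC=C(C)C)c1OC
F2 | step 11 | rac-1-{4-[(tert-butyldimethylsilyl)oxy]-3-(3-methylbut-2-en-1-yl)phenyl}ethan-1-ol | CC(O)c1ccc(O[Si](C)(C)C(C)(C)C)c(CC=C(C)C)c1
F3 | step 11 | 1-{4-[(tert-butyldimethylsilyl)oxy]-3-(3-methylbut-2-en-1-yl)phenyl}ethan-1-one | CC(=O)c1ccc(O[Si](C)(C)C(C)(C)C)c(CC=C(C)C)c1
F4 | step 9 | 4,4-dimethoxybut-3-en-2-one | COC(OC)=CC(C)=O
F5 | step 9 | 3-iodo-4,4-dimethoxybut-3-en-2-one | COC(OC)=C(I)C(C)=O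
F6 | step 8 | 4-methylpent-3-enal | CC(C)=CCC=O
F7 | step 8 | rac-1-(diphenylphosphoryl)-1,1-dimethoxy-5-methylhex-4-en-2-ol | COC(OC)(C(O)CC=C(C)C)P(=O)(c1ccccc1)c1ccccc1
F8 | step 1 | 4-(prop-2-en-1-yloxy)benzaldehyde | C=CCOc1ccc(C=O)cc1
F9 | step 1 | 4-hydroxy-3-(prop-2-en-1-yl)benzaldehyde | C=CCc1cc(C=O)ccc1O
F10 | step 1 | 4-[(tert-butyldimethylsilyl)oxy]-3-(prop-2-en-1-yl)benzaldehyde | C=CCc1cc(C=O)ccc1O[Si](C)(C)C(C)(C)C
F0 | step 12 | none | none
A1 | alternative 1 | 3-[2-methoxy-4-(methoxymethoxy)-3-(3-methylbut-2-en-1-yl)phenyl]-5-[4-(methoxymethoxy)-3-(3-methylbut-2-en-1-yl)phenyl]isoxazole | COc1c(-c2cc(-c3ccc(OCOC)c(CC=C(C)C)c3)on2)ccc(OCOC)c1CC=C(C)C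
A2 | alternative 1 | (E)-2-methoxy-4-(methoxymethoxy)-3-(3-methylbut-2-en-1-yl)benzaldehyde oxime | COc1c(/C=N/O)ccc(OCOC)c1CC=C(C)C
A3 | alternative 1 | 2-methoxy-4-(methoxymethoxy)-3-(3-methylbut-2-en-1-yl)benzonitrile oxide | COc1c(C#[N+][O-])ccc(OCOC)c1CC=C(C)C
A4 | alternative 1 | 4-ethynyl-1-(methoxymethoxy)-2-(3-methylbut-2-en-1-yl)benzene | C#Cc1ccc(OCOC)c(CC=C(C)C)c1
A5 | alternative 2 | 1-[2-methoxy-4-(methoxymethoxy)-3-(3-methylbut-2-en-1-yl)phenyl]-3-[4-(methoxymethoxy)-3-(3-methylbut-2-en-1-yl)phenyl]propane-1,3-dione | COc1c(C(=O)CC(=O)c2ccc(OCOC)c(CC=C(C)C)c2)ccc(OCOC)c1CC=C(C)C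
A6 | alternative 2 | 1-[3-iodo-2-methoxy-4-(methoxymethoxy)phenyl]-3-[3-iodo-4-(methoxymethoxy)phenyl]propane-1,3-dione | COc1c(C(=O)CC(=O)c2ccc(OCOC)c(I)c2)ccc(OCOC)c1I
A7 | alternative 2 | prenylzinc bromide | CC(C)=CC[Zn]Br
A8 | alternative 3 | 3-[2-methoxy-4-(methoxymethoxy)-3-(3-methylbut-2-en-1-yl)phenyl]-1-[4-(methoxymethoxy)-3-(3-methylbut-2-en-1-yl)phenyl]prop-2-yn-1-one | COc1c(C#CC(=O)c2ccc(OCOC)c(CC=C(C)C)c2)ccc(OCOC)c1CC=C(C)C
A9 | alternative 3 | 4-iodo-1-(methoxymethoxy)-2-(3-methylbut-2-en-1-yl)benzene | COCOc1ccc(I)cc1CC=C(C)C
A10 | alternative 3 | 1-ethynyl-2-methoxy-4-(methoxymethoxy)-3-(3-methylbut-2-en-1-yl)benzene | C#Cc1ccc(OCOC)c(CC=C(C)C)c1OC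
A11 | alternative 3 | carbon monoxide | [C-]#[O+]
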